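**Strategy.** The route rests on reading C8 (the exocyclic-methylene carbon of ring B) and C13 (the β-carbon of the ring C enone) as the two carbonyls of a 1,5-diketone linked through C9, C11 and C12. An intramolecular de Mayo reaction of β-diketone 21 adds the C8=C12 enol across the C9=C11 vinyl group on C10 of ring A, forming C8–C9 and C11–C12, closing ring B and, after retro-aldol scission of C8–C12, giving diketone 24 with C9 set by equilibration. Precursor 21 joins a vinyl-bearing ring A aldehyde and a ring D methyl ketone, each made by an enantioselective Diels–Alder reaction; methylenation, deprotection and enamine aldol closure of ring C finish the synthesis.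

Key step: step 17

Locants are those of the target: ring A is C1–C5 and C10, ring B C5–C10, the linker C11–C12, ring C C13–C18, ring D C17–C22. β is the face of the C10 and C18 methyl groups.

Assumption (remark on the chemistry): the sense of induction in steps 3 and 11 is taken from the formyl C–H···O binding model of enal–oxazaborolidinium complexes, which predicts that the (R)-catalyst exposes the Cα-Si face of a 2-methyl-2-enal; should the first cycloadduct prove antipodal, the (S)-catalyst is used with no other change.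

**Route**

Step 1
Reactants: 1 4-methylpent-1-en-3-one
Product: 2 tert-butyl(dimethyl)[(4-methylpenta-1,3-dien-3-yl)oxy]silane
Conditions: TBSOTf, Et3N, Et2O, 0 → 23 °C
Reagents that add atoms: tert-butyldimethylsilyl trifluoromethanesulfonate, CC(C)(C)[Si](C)(C)OS(=O)(=O)C(F)(F)F
Why: Soft enolisation (silyl triflate and amine): the isopropyl C–H is the only enolisable position, so the cross-conjugated 2-silyloxy diene forms as a single regioisomer, and no stereochemical issue arises because the enol terminus carries two methyl groups.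

Step 2
Reactants: 3 methyl 4-oxobutanoate; 4 2-(triphenylphosphoranylidene)propanal
Product: 5 methyl (4E)-5-methyl-6-oxohex-4-enoate
Conditions: toluene, 80 °C
Reagents that add atoms: none
Why: Wittig olefination with a formyl-stabilised ylide, which reacts with the aldehyde but not with the ester and gives the E-configured 2-methyl enal through the reversibly formed, more stable oxaphosphetane.

Step 3
Reactants: 2 tert-butyl(dimethyl)[(4-methylpenta-1,3-dien-3-yl)oxy]silane; 5 methyl (4E)-5-methyl-6-oxohex-4-enoate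
Product: 6 methyl 3-[(1S,6S)-3-[tert-butyl(dimethyl)silyl]oxy-6-formyl-2,2,6-trimethylcyclohex-3-en-1-yl]propanoate
Conditions: (R)-1-(2-methylphenyl)-3,3-diphenyltetrahydro-1H,3H-pyrrolo[1,2-c][1,3,2]oxazaborole (20 mol %), Tf2NH (17 mol %), CH2Cl2, −78 → −20 °C; Et3N quench
Reagents that add atoms: none
Why: Enantioselective Diels–Alder reaction under chiral oxazaborolidinium catalysis: the oxygen-activated CMe2 terminus of 2 bonds to the enal β-carbon (C4–C5) and the CH2 terminus to the α-carbon (C1–C10), suprafacial addition to the E-enal places the C5 side chain cis to the C10 methyl group (C5–H cis to the formyl group), and attack on the exposed Cα-Si face of the boron-bound enal sets C5 and C10 together (5S,10S in 6).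

Step 4
Reactants: 6 methyl 3-[(1S,6S)-3-[tert-butyl(dimethyl)silyl]oxy-6-formyl-2,2,6-trimethylcyclohex-3-en-1-yl]propanoate
Product: 8 methyl 3-[(1R,6R)-6-ethenyl-2,2,6-trimethyl-3-oxocyclohexyl]propanoate, via vinyl silyl enol ether 7 (not isolated)
Conditions: Ph3PCH3Br, KN(SiMe3)2, THF, −78 → 23 °C; then 1 M HCl, 23 °C
Reagents that add atoms: methylenetriphenylphosphorane (made from methyltriphenylphosphonium bromide), C=P(c1ccccc1)(c1ccccc1)c1ccccc1
Why: Wittig methylenation of the non-enolisable aldehyde on the quaternary C10 (ester and silyl enol ether do not react with the ylide at this temperature), then acid hydrolysis of the silyl enol ether in the same flask to unveil the C3 ketone; no stereocentre is touched.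

Step 5
Reactants: 8 methyl 3-[(1R,6R)-6-ethenyl-2,2,6-trimethyl-3-oxocyclohexyl]propanoate
Product: 9 methyl 3-[(1R,3S,6R)-6-ethenyl-3-hydroxy-2,2,6-trimethylcyclohexyl]propanoate
Conditions: NaBH4, MeOH, 0 °C
Reagents that add atoms: none
Why: Borohydride reduction of a 2,2-dimethylcyclohexanone: on the chair that keeps the C5 chain and the C10 vinyl group equatorial, hydride enters axially from the face of C5–H, opposite the axial C4 and C10 methyl groups, to give the equatorial 3β-alcohol (C3 S), while the methyl ester is inert at 0 °C.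

Step 6
Reactants: 9 methyl 3-[(1R,3S,6R)-6-ethenyl-3-hydroxy-2,2,6-trimethylcyclohexyl]propanoate
Product: 10 methyl 3-[(1R,3S,6R)-6-ethenyl-2,2,6-trimethyl-3-(triethylsilyloxy)cyclohexyl]propanoate
Conditions: TESOTf, 2,6-lutidine, CH2Cl2, −78 → 0 °C
Reagents that add atoms: triethylsilyl trifluoromethanesulfonate, CC[Si](CC)(CC)OS(=O)(=O)C(F)(F)F
Why: Silyl ether formation with the silyl triflate, needed for this hindered alcohol next to the gem-dimethyl carbon; the triethylsilyl group is chosen because it withstands amide bases, ylides and irradiation yet is cleaved by the dilute acid that opens the ketals in step 19.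

Step 7
Reactants: 10 methyl 3-[(1R,3S,6R)-6-ethenyl-2,2,6-trimethyl-3-(triethylsilyloxy)cyclohexyl]propanoate
Product: 11 3-[(1R,3S,6R)-6-ethenyl-2,2,6-trimethyl-3-(triethylsilyloxy)cyclohexyl]propanal
Conditions: i-Bu2AlH (1.1 equiv), CH2Cl2, −78 °C
Reagents that add atoms: none
Why: Partial reduction of the methyl ester with one equivalent of i-Bu2AlH at −78 °C, where the tetrahedral aluminium alkoxide persists until work-up and then releases the aldehyde; alkene and silyl ether are inert.

Step 8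
Reactants: 12 methyl 3-oxopentanoate
Product: 13 methyl 2-(2-ethyl-1,3-dioxolan-2-yl)acetate
Conditions: HOCH2CH2OH, TsOH·H2O (cat.), benzene, reflux with azeotropic removal of water
Reagents that add atoms: ethane-1,2-diol, OCCO
Why: Acid-catalysed ketalisation driven by removal of water protects the ketone of the β-keto ester, so that the ester can be reduced and the future C15 carbonyl carried as a spectator.

Step 9
Reactants: 13 methyl 2-(2-ethyl-1,3-dioxolan-2-yl)acetate
Product: 14 2-(2-ethyl-1,3-dioxolan-2-yl)acetaldehyde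
Conditions: i-Bu2AlH (1.1 equiv), CH2Cl2, −78 °C
Reagents that add atoms: none
Why: Partial ester reduction as in step 7; the dioxolane is inert to the hydride, and the aldehyde is used without delay.

Step 10
Reactants: 14 2-(2-ethyl-1,3-dioxolan-2-yl)acetaldehyde; 4 2-(triphenylphosphoranylidene)propanal
Product: 15 (2E)-4-(2-ethyl-1,3-dioxolan-2-yl)-2-methylbut-2-enal
Conditions: toluene, 80 °C
Reagents that add atoms: none
Why: Wittig olefination as in step 2; the stabilised ylide gives the E-enal and the dioxolane is inert under the neutral conditions.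

Step 11
Reactants: 2 tert-butyl(dimethyl)[(4-methylpenta-1,3-dien-3-yl)oxy]silane; 15 (2E)-4-(2-ethyl-1,3-dioxolan-2-yl)-2-methylbut-2-enal
Product: 16 (1S,6S)-4-[tert-butyl(dimethyl)silyl]oxy-6-[(2-ethyl-1,3-dioxolan-2-yl)methyl]-1,5,5-trimethylcyclohex-3-ene-1-carbaldehyde
Conditions: (R)-1-(2-methylphenyl)-3,3-diphenyltetrahydro-1H,3H-pyrrolo[1,2-c][1,3,2]oxazaborole (20 mol %), Tf2NH (17 mol %), CH2Cl2, −78 → −20 °C; Et3N quench
Reagents that add atoms: none
Why: Enantioselective Diels–Alder reaction as in step 3 with the same catalyst enantiomer: bonds C22–C17 and C19–C18 form with the ring D side chain cis to the C18 methyl group (from the E-enal), and attack on the Cα-Si face sets C17 and C18 (1S,6S in 16), the formyl group being a better donor to boron than the dioxolane.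

Step 12
Reactants: 16 (1S,6S)-4-[tert-butyl(dimethyl)silyl]oxy-6-[(2-ethyl-1,3-dioxolan-2-yl)methyl]-1,5,5-trimethylcyclohex-3-ene-1-carbaldehyde
Product: 17 1-[(1S,6R)-4-[tert-butyl(dimethyl)silyl]oxy-6-[(2-ethyl-1,3-dioxolan-2-yl)methyl]-1,5,5-trimethylcyclohex-3-en-1-yl]ethan-1-ol (both carbinol epimers)
Conditions: MeMgBr, THF, −78 °C; H2O quench
Reagents that add atoms: methylmagnesium bromide, C[Mg]Br
Why: Grignard addition to the non-enolisable aldehyde on the quaternary C18; silyl enol ether and ketal are inert, and the configuration of the new carbinol carbon is irrelevant because it is oxidised in step 13.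

Step 13
Reactants: 17 1-[(1S,6R)-4-[tert-butyl(dimethyl)silyl]oxy-6-[(2-ethyl-1,3-dioxolan-2-yl)methyl]-1,5,5-trimethylcyclohex-3-en-1-yl]ethan-1-ol
Product: 18 1-[(1S,6S)-4-[tert-butyl(dimethyl)silyl]oxy-6-[(2-ethyl-1,3-dioxolan-2-yl)methyl]-1,5,5-trimethylcyclohex-3-en-1-yl]ethan-1-one
Conditions: Dess–Martin periodinane, pyridine, CH2Cl2, 0 → 23 °C
Reagents that add atoms: none
Why: Dess–Martin oxidation of the secondary alcohol to the methyl ketone under pyridine buffering, which protects the silyl enol ether and the ketal from the acetic acid released.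

Step 14
Reactants: 18 1-[(1S,6S)-4-[tert-butyl(dimethyl)silyl]oxy-6-[(2-ethyl-1,3-dioxolan-2-yl)methyl]-1,5,5-trimethylcyclohex-3-en-1-yl]ethan-1-one
Product: 19 1-[(7S,8S)-7-[(2-ethyl-1,3-dioxolan-2-yl)methyl]-6,6,8-trimethyl-1,4-dioxaspiro[4.5]decan-8-yl]ethan-1-one
Conditions: HOCH2CH2OH (10 equiv), TsOH·H2O (5 mol %), CH2Cl2, 23 °C
Reagents that add atoms: ethane-1,2-diol, OCCO
Why: Acid-catalysed exchange of the silyl enol ether with the diol (protonation at C20, capture of the silyloxycarbenium ion by glycol, loss of silanol and ring closure) gives the C21 dioxolane without forming water, so the C13 methyl ketone on the quaternary carbon, which ketalises only under forcing dehydration, stays free and the C15 dioxolane stays closed.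

Step 15
Reactants: 19 1-[(7S,8S)-7-[(2-ethyl-1,3-dioxolan-2-yl)methyl]-6,6,8-trimethyl-1,4-dioxaspiro[4.5]decan-8-yl]ethan-1-one; 11 3-[(1R,3S,6R)-6-ethenyl-2,2,6-trimethyl-3-(triethylsilyloxy)cyclohexyl]propanal
Product: 20 5-[(1R,3S,6R)-6-ethenyl-2,2,6-trimethyl-3-(triethylsilyloxy)cyclohexyl]-1-[(7S,8S)-7-[(2-ethyl-1,3-dioxolan-2-yl)methyl]-6,6,8-trimethyl-1,4-dioxaspiro[4.5]decan-8-yl]-3-hydroxypentan-1-one (both carbinol epimers)
Conditions: LiN(i-Pr)2, THF, −78 °C, 19; then 11, −78 °C; aq. NH4Cl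
Reagents that add atoms: none
Why: Directed aldol addition: 19 can enolise only at its methyl group (C12) because C18 is quaternary, and the lithium enolate adds to the aldehyde at −78 °C faster than proton transfer; the new carbinol centre (C8) is oxidised in step 16, so its configuration is irrelevant.

Step 16
Reactants: 20 5-[(1R,3S,6R)-6-ethenyl-2,2,6-trimethyl-3-(triethylsilyloxy)cyclohexyl]-1-[(7S,8S)-7-[(2-ethyl-1,3-dioxolan-2-yl)methyl]-6,6,8-trimethyl-1,4-dioxaspiro[4.5]decan-8-yl]-3-hydroxypentan-1-one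
Product: 21 5-[(1R,3S,6R)-6-ethenyl-2,2,6-trimethyl-3-(triethylsilyloxy)cyclohexyl]-1-[(7S,8S)-7-[(2-ethyl-1,3-dioxolan-2-yl)methyl]-6,6,8-trimethyl-1,4-dioxaspiro[4.5]decan-8-yl]pentane-1,3-dione
Conditions: Dess–Martin periodinane (1.2 equiv), pyridine, CH2Cl2, 23 °C
Reagents that add atoms: none
Why: Dess–Martin oxidation of the β-hydroxy ketone gives the 1,3-diketone, which rests as the hydrogen-bonded enol; ketals, silyl ether and the vinyl group are untouched.

Step 17
Reactants: 21 5-[(1R,3S,6R)-6-ethenyl-2,2,6-trimethyl-3-(triethylsilyloxy)cyclohexyl]-1-[(7S,8S)-7-[(2-ethyl-1,3-dioxolan-2-yl)methyl]-6,6,8-trimethyl-1,4-dioxaspiro[4.5]decan-8-yl]pentane-1,3-dione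
Product: 24 (1R,4aR,6S,8aS)-1-[3-[(7S,8S)-7-[(2-ethyl-1,3-dioxolan-2-yl)methyl]-6,6,8-trimethyl-1,4-dioxaspiro[4.5]decan-8-yl]-3-oxopropyl]-5,5,8a-trimethyl-6-(triethylsilyloxy)octahydronaphthalen-2(1H)-one, via cyclobutanol photoadduct 22 (not isolated), via C9-epimeric 1,5-diketone 23 (not isolated)
Conditions: hν (medium-pressure Hg lamp, Pyrex, λ > 300 nm), degassed cyclohexane (5 mM), 20 °C; then NaOMe (0.2 equiv), MeOH, 23 °C
Reagents that add atoms: none
Why: The hydrogen-bonded enol of 21 (C8(OH)=C12–C13=O) is the only chromophore absorbing above 300 nm; its triplet adds to the C9=C11 vinyl group stepwise, C8 bonding to C9 first and the 1,4-biradical collapsing through C11–C12 to cyclobutanol 22, a β-hydroxy ketone whose strained C8–C12 bond breaks by retro-aldol to the 1,5-diketone. The closest known reaction type is the intramolecular de Mayo reaction ([2+2] photocycloaddition of an enolised 1,3-diketone to an alkene followed by retro-aldol opening). Ring B closes in a 6-exo-trig mode across the four-atom tether C7–C6–C5–C10, the cyclobutane being a transient four-membered ring formed by biradical recombination and opened again. The one new stereocentre that survives, C9, lies α to the C8 ketone and is settled by base equilibration (23 to 24) with the C11 chain equatorial on the face of the C10 methyl group (the arrangement that is C9 S in 27), while C5 and C10 are fixed beforehand. The step needs the parallel (C8–C9/C11–C12) over the crossed (C8–C11/C9–C12) mode and the C8 over the C13 enol terminus; ring A holds the C5 chain and the C10 vinyl group trans-diequatorial, so C8 reaches C9 through a chair-like six-membered array, whereas the C13 enol could reach the alkene only through rings of seven or more atoms. Ketals and the silyl ether do not absorb at this wavelength, and irradiation is stopped at full conversion to spare the product ketones.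

Step 18
Reactants: 24 (1R,4aR,6S,8aS)-1-[3-[(7S,8S)-7-[(2-ethyl-1,3-dioxolan-2-yl)methyl]-6,6,8-trimethyl-1,4-dioxaspiro[4.5]decan-8-yl]-3-oxopropyl]-5,5,8a-trimethyl-6-(triethylsilyloxy)octahydronaphthalen-2(1H)-one
Product: 25 1-[(7S,8S)-7-[(2-ethyl-1,3-dioxolan-2-yl)methyl]-6,6,8-trimethyl-1,4-dioxaspiro[4.5]decan-8-yl]-3-[(1S,4aR,6S,8aR)-5,5,8a-trimethyl-2-methylidene-6-(triethylsilyloxy)decahydronaphthalen-1-yl]propan-1-one
Conditions: Ph3PCH3Br, KOt-Bu, THF, 0 → 45 °C
Reagents that add atoms: methylenetriphenylphosphorane (made from methyltriphenylphosphonium bromide), C=P(c1ccccc1)(c1ccccc1)c1ccccc1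
Why: Wittig methylenation, chemoselective for the ring B ketone at C8 because the C13 carbonyl is flanked by the quaternary C18; any epimerisation at C9 by the basic ylide returns the equatorial chain, and once C8 is an alkene carbon C9 is configurationally fixed.

Step 19
Reactants: 25 1-[(7S,8S)-7-[(2-ethyl-1,3-dioxolan-2-yl)methyl]-6,6,8-trimethyl-1,4-dioxaspiro[4.5]decan-8-yl]-3-[(1S,4aR,6S,8aR)-5,5,8a-trimethyl-2-methylidene-6-(triethylsilyloxy)decahydronaphthalen-1-yl]propan-1-one
Product: 26 3-[(1S,4aR,6S,8aR)-6-hydroxy-5,5,8a-trimethyl-2-methylidenedecahydronaphthalen-1-yl]-1-[(1S,2S)-1,3,3-trimethyl-4-oxo-2-(2-oxobutyl)cyclohexyl]propan-1-one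
Conditions: 1 M HCl, THF, 23 °C
Reagents that add atoms: water, O
Why: Aqueous acid hydrolysis of both dioxolanes and of the triethylsilyl ether in one operation (acetal hydrolysis and silyl ether cleavage); dilute acid at 23 °C should leave the exocyclic C8 methylene in place, and water intercepts the C15 oxocarbenium ion before any enol can.

Step 20
Reactants: 26 3-[(1S,4aR,6S,8aR)-6-hydroxy-5,5,8a-trimethyl-2-methylidenedecahydronaphthalen-1-yl]-1-[(1S,2S)-1,3,3-trimethyl-4-oxo-2-(2-oxobutyl)cyclohexyl]propan-1-one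
Product: 27 lamesticumin C
Conditions: pyrrolidine (2 equiv), AcOH (1 equiv), toluene, 60 °C
Reagents that add atoms: none
Why: Amine-catalysed intramolecular aldol condensation (the ring-closing half of a Robinson annulation): only the C15 ketone, with methylene groups on both sides, forms an enamine, whereas C13 and C21 each adjoin a quaternary carbon, so C14 is the only nucleophile and C13 the only carbonyl it can reach through a six-membered (6-enolexo-exo-trig) closure that ends in a conjugated enone, which avoids the competing closure of C12 onto C15 that an enolate medium would allow; dehydration gives the tetrasubstituted C13=C14 enone and no stereocentre is formed or epimerised.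

**Compound list**

1 | 4-methylpent-1-en-3-one | C=CC(=O)C(C)C | starting material
2 | tert-butyl(dimethyl)[(4-methylpenta-1,3-dien-3-yl)oxy]silane | C=CC(O[Si](C)(C)C(C)(C)C)=C(C)C | intermediate
3 | methyl 4-oxobutanoate | COC(=O)CCC=O | starting material
4 | 2-(triphenylphosphoranylidene)propanal | CC(C=O)=P(c1ccccc1)(c1ccccc1)c1ccccc1 | starting material
5 | methyl (4E)-5-methyl-6-oxohex-4-enoate | COC(=O)CC/C=C(\C)C=O | intermediate
6 | methyl 3-[(1S,6S)-3-[tert-butyl(dimethyl)silyl]oxy-6-formyl-2,2,6-trimethylcyclohex-3-en-1-yl]propanoate (ring A cycloadduct; C5–H cis to CHO) | O=C[C@@]1(C)CC=C(O[Si](C)(C)C(C)(C)C)C(C)(C)[C@@H]1CCC(=O)OC | intermediate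
7 | methyl 3-[(1R,6R)-3-[tert-butyl(dimethyl)silyl]oxy-6-ethenyl-2,2,6-trimethylcyclohex-3-en-1-yl]propanoate (not isolated) | C=C[C@@]1(C)CC=C(O[Si](C)(C)C(C)(C)C)C(C)(C)[C@@H]1CCC(=O)OC | intermediate
8 | methyl 3-[(1R,6R)-6-ethenyl-2,2,6-trimethyl-3-oxocyclohexyl]propanoate | C=C[C@@]1(C)CCC(=O)C(C)(C)[C@@H]1CCC(=O)OC | intermediate
9 | methyl 3-[(1R,3S,6R)-6-ethenyl-3-hydroxy-2,2,6-trimethylcyclohexyl]propanoate | C=C[C@@]1(C)CC[C@H](O)C(C)(C)[C@@H]1CCC(=O)OC | intermediate
10 | methyl 3-[(1R,3S,6R)-6-ethenyl-2,2,6-trimethyl-3-(triethylsilyloxy)cyclohexyl]propanoate | C=C[C@@]1(C)CC[C@H](O[Si](CC)(CC)CC)C(C)(C)[C@@H]1CCC(=O)OC | intermediate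
11 | 3-[(1R,3S,6R)-6-ethenyl-2,2,6-trimethyl-3-(triethylsilyloxy)cyclohexyl]propanal | C=C[C@@]1(C)CC[C@H](O[Si](CC)(CC)CC)C(C)(C)[C@@H]1CCC=O | intermediate
12 | methyl 3-oxopentanoate | CCC(=O)CC(=O)OC | starting material
13 | methyl 2-(2-ethyl-1,3-dioxolan-2-yl)acetate | CCC1(CC(=O)OC)OCCO1 | intermediate
14 | 2-(2-ethyl-1,3-dioxolan-2-yl)acetaldehyde | CCC1(CC=O)OCCO1 | intermediate
15 | (2E)-4-(2-ethyl-1,3-dioxolan-2-yl)-2-methylbut-2-enal | CCC1(C/C=C(\C)C=O)OCCO1 | intermediate
16 | (1S,6S)-4-[tert-butyl(dimethyl)silyl]oxy-6-[(2-ethyl-1,3-dioxolan-2-yl)methyl]-1,5,5-trimethylcyclohex-3-ene-1-carbaldehyde (ring D cycloadduct; C17–H cis to CHO) | O=C[C@@]1(C)CC=C(O[Si](C)(C)C(C)(C)C)C(C)(C)[C@@H]1CC1(CC)OCCO1 | intermediate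
17 | 1-[(1S,6R)-4-[tert-butyl(dimethyl)silyl]oxy-6-[(2-ethyl-1,3-dioxolan-2-yl)methyl]-1,5,5-trimethylcyclohex-3-en-1-yl]ethan-1-ol (both carbinol epimers) | CC(O)[C@@]1(C)CC=C(O[Si](C)(C)C(C)(C)C)C(C)(C)[C@@H]1CC1(CC)OCCO1 | intermediate
18 | 1-[(1S,6S)-4-[tert-butyl(dimethyl)silyl]oxy-6-[(2-ethyl-1,3-dioxolan-2-yl)methyl]-1,5,5-trimethylcyclohex-3-en-1-yl]ethan-1-one | CC(=O)[C@@]1(C)CC=C(O[Si](C)(C)C(C)(C)C)C(C)(C)[C@@H]1CC1(CC)OCCO1 | intermediate
19 | 1-[(7S,8S)-7-[(2-ethyl-1,3-dioxolan-2-yl)methyl]-6,6,8-trimethyl-1,4-dioxaspiro[4.5]decan-8-yl]ethan-1-one (ring D methyl ketone) | CC(=O)[C@@]1(C)CCC2(OCCO2)C(C)(C)[C@@H]1CC1(CC)OCCO1 | intermediate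
20 | 5-[(1R,3S,6R)-6-ethenyl-2,2,6-trimethyl-3-(triethylsilyloxy)cyclohexyl]-1-[(7S,8S)-7-[(2-ethyl-1,3-dioxolan-2-yl)methyl]-6,6,8-trimethyl-1,4-dioxaspiro[4.5]decan-8-yl]-3-hydroxypentan-1-one (both carbinol epimers) | C=C[C@@]1(C)CC[C@H](O[Si](CC)(CC)CC)C(C)(C)[C@@H]1CCC(O)CC(=O)[C@@]1(C)CCC2(OCCO2)C(C)(C)[C@@H]1CC1(CC)OCCO1 | intermediate
21 | 5-[(1R,3S,6R)-6-ethenyl-2,2,6-trimethyl-3-(triethylsilyloxy)cyclohexyl]-1-[(7S,8S)-7-[(2-ethyl-1,3-dioxolan-2-yl)methyl]-6,6,8-trimethyl-1,4-dioxaspiro[4.5]decan-8-yl]pentane-1,3-dione (C8/C13 β-diketone, mainly enol; precursor of the key step) | C=C[C@@]1(C)CC[C@H](O[Si](CC)(CC)CC)C(C)(C)[C@@H]1CCC(=O)CC(=O)[C@@]1(C)CCC2(OCCO2)C(C)(C)[C@@H]1CC1(CC)OCCO1 | intermediate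
22 | cyclobutanol photoadduct of 21: C8(OH)–C9–C11–C12 cyclobutane fused to ring B at C8–C9, the ring D acyl group (C13) on C12; configuration at C8/C9/C12 undefined (not isolated) | OC12CC[C@H]3C(C)(C)[C@@H](O[Si](CC)(CC)CC)CC[C@]3(C)C1CC2C(=O)[C@@]1(C)CCC2(OCCO2)C(C)(C)[C@@H]1CC1(CC)OCCO1 | intermediate
23 | 24 as the mixture of both C9 epimers (not isolated) | O=C1CC[C@H]2C(C)(C)[C@@H](O[Si](CC)(CC)CC)CC[C@]2(C)C1CCC(=O)[C@@]1(C)CCC2(OCCO2)C(C)(C)[C@@H]1CC1(CC)OCCO1 | intermediate
24 | (1R,4aR,6S,8aS)-1-[3-[(7S,8S)-7-[(2-ethyl-1,3-dioxolan-2-yl)methyl]-6,6,8-trimethyl-1,4-dioxaspiro[4.5]decan-8-yl]-3-oxopropyl]-5,5,8a-trimethyl-6-(triethylsilyloxy)octahydronaphthalen-2(1H)-one (C8,C13-diketone with rings A, B and D; C9 chain equatorial, β) | O=C1CC[C@H]2C(C)(C)[C@@H](O[Si](CC)(CC)CC)CC[C@]2(C)[C@H]1CCC(=O)[C@@]1(C)CCC2(OCCO2)C(C)(C)[C@@H]1CC1(CC)OCCO1 | intermediate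
25 | 1-[(7S,8S)-7-[(2-ethyl-1,3-dioxolan-2-yl)methyl]-6,6,8-trimethyl-1,4-dioxaspiro[4.5]decan-8-yl]-3-[(1S,4aR,6S,8aR)-5,5,8a-trimethyl-2-methylidene-6-(triethylsilyloxy)decahydronaphthalen-1-yl]propan-1-one | C=C1CC[C@H]2C(C)(C)[C@@H](O[Si](CC)(CC)CC)CC[C@]2(C)[C@H]1CCC(=O)[C@@]1(C)CCC2(OCCO2)C(C)(C)[C@@H]1CC1(CC)OCCO1 | intermediate
26 | 3-[(1S,4aR,6S,8aR)-6-hydroxy-5,5,8a-trimethyl-2-methylidenedecahydronaphthalen-1-yl]-1-[(1S,2S)-1,3,3-trimethyl-4-oxo-2-(2-oxobutyl)cyclohexyl]propan-1-one | C=C1CC[C@H]2C(C)(C)[C@@H](O)CC[C@]2(C)[C@H]1CCC(=O)[C@@]1(C)CCC(=O)C(C)(C)[C@@H]1CC(=O)CC | intermediate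
27 | lamesticumin C, (3S,5R,9S,10R,17R,18S) in the locants used here | C=C1CC[C@H]2C(C)(C)[C@@H](O)CC[C@]2(C)[C@H]1CCC1=C(C)C(=O)C[C@H]2C(C)(C)C(=O)CC[C@]12C | target

**Count**

Total steps: 20. Longest linear sequence: 13 steps (12 → 27, steps 8–20).

**Steps most likely to fail**

1. Step 17 (key step). The excited enol may add in the crossed sense (C8 to C11, seven-membered ring), or may fail to engage the vinyl group on the quaternary C10 before α-cleavage of the tert-alkyl ketone or secondary photolysis of the product sets in. Fallback, setting out from 11 and 19 and returning at 24: the two bonds are made thermally and one at a time. Aldehyde 11 is condensed with NH2OH·HCl and pyridine to the oxime F1. NaOCl in CH2Cl2 generates the nitrile oxide F2, which undergoes intramolecular 1,3-dipolar cycloaddition to the C10 vinyl group; the four-atom tether enforces the fused mode (C8–C9 bond, ring B) and gives the isoxazoline F3. Hydrogenolysis of the N–O bond (H2, Raney Ni, B(OH)3, MeOH–H2O) gives the β-hydroxy ketone F4. Mesylation (MsCl, Et3N) to the mesylate F5 and elimination with DBU give the α-methylene ketone F6. Michael addition of the lithium enolate of 19 (LiN(i-Pr)2, THF, −78 → 0 °C) to F6 forms C11–C12, and NaOMe/MeOH equilibration of C9 as in step 17 delivers 24.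

2. Step 11. The hindered diene and the trisubstituted enal may combine so slowly that protodesilylation of 2 or ionisation of the dioxolane at the cationic boron centre takes over, or facial discrimination may be insufficient (step 3 uses the same catalyst without the ketal and is rated safer). Fallback, setting out from 2 and 15 and returning at 19: asymmetric catalysis is given up for a racemic cycloaddition and a resolution. Me2AlCl (CH2Cl2, −78 → −20 °C) promotes the same cycloaddition to the racemic adduct F7. Steps 12–14 are run unchanged to give the racemic carbinol F8, the racemic methyl ketone F9 and the racemic bis-ketal F10. Preparative chromatography on a chiral stationary phase (amylose tris(3,5-dimethylphenylcarbamate), supercritical CO2/MeOH) separates 19 from its enantiomer F11.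

3. Step 18. The basic ylide may enolise the 1,5-diketone instead of adding, so that conversion stalls, or forcing conditions may erode the preference for C8 over C13. Fallback, setting out from 24 and returning at 25: a two-stage Peterson olefination. Me3SiCH2Li premixed with anhydrous CeCl3 (THF, −78 °C), a weakly basic nucleophile, adds to the less hindered C8 carbonyl to give the β-hydroxysilane F12, and KH (THF, 0 → 23 °C) effects syn-elimination to 25.

**Further compounds**

F1 | step 17 | oxime of aldehyde 11 | C=C[C@@]1(C)CC[C@H](O[Si](CC)(CC)CC)C(C)(C)[C@@H]1CCC=NO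
F2 | step 17 | nitrile oxide from F1 (transient) | C=C[C@@]1(C)CC[C@H](O[Si](CC)(CC)CC)C(C)(C)[C@@H]1CCC#[N+][O-]
F3 | step 17 | isoxazoline fused to ring B at C8–C9 (O on C11; C9 undefined) | N1=C2CC[C@H]3C(C)(C)[C@@H](O[Si](CC)(CC)CC)CC[C@]3(C)C2CO1
F4 | step 17 | 9-(hydroxymethyl) 8-ketone of rings A and B (C9 undefined) | O=C1CC[C@H]2C(C)(C)[C@@H](O[Si](CC)(CC)CC)CC[C@]2(C)C1CO
F5 | step 17 | methanesulfonate of F4 | O=C1CC[C@H]2C(C)(C)[C@@H](O[Si](CC)(CC)CC)CC[C@]2(C)C1COS(C)(=O)=O
F6 | step 17 | 9-methylidene 8-ketone of rings A and B (C9=C11 enone) | C=C1C(=O)CC[C@H]2C(C)(C)[C@@H](O[Si](CC)(CC)CC)CC[C@]12C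
F7 | step 11 | racemic 16 | O=C[C@@]1(C)CC=C(O[Si](C)(C)C(C)(C)C)C(C)(C)[C@@H]1CC1(CC)OCCO1.O=C[C@]1(C)CC=C(O[Si](C)(C)C(C)(C)C)C(C)(C)[C@H]1CC1(CC)OCCO1
F8 | step 11 | racemic 17 (carbinol epimers) | CC(O)[C@@]1(C)CC=C(O[Si](C)(C)C(C)(C)C)C(C)(C)[C@@H]1CC1(CC)OCCO1.CC(O)[C@]1(C)CC=C(O[Si](C)(C)C(C)(C)C)C(C)(C)[C@H]1CC1(CC)OCCO1
F9 | step 11 | racemic 18 | CC(=O)[C@@]1(C)CC=C(O[Si](C)(C)C(C)(C)C)C(C)(C)[C@@H]1CC1(CC)OCCO1.CC(=O)[C@]1(C)CC=C(O[Si](C)(C)C(C)(C)C)C(C)(C)[C@H]1CC1(CC)OCCO1
F10 | step 11 | racemic 19 | CC(=O)[C@@]1(C)CCC2(OCCO2)C(C)(C)[C@@H]1CC1(CC)OCCO1.CC(=O)[C@]1(C)CCC2(OCCO2)C(C)(C)[C@H]1CC1(CC)OCCO1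
F11 | step 11 | enantiomer of 19, 1-[(7R,8R)-7-[(2-ethyl-1,3-dioxolan-2-yl)methyl]-6,6,8-trimethyl-1,4-dioxaspiro[4.5]decan-8-yl]ethan-1-one | CC(=O)[C@]1(C)CCC2(OCCO2)C(C)(C)[C@H]1CC1(CC)OCCO1
F12 | step 18 | C8 tertiary alcohol bearing CH2SiMe3 (β-hydroxysilane from 24; C8 undefined) | C[Si](C)(C)CC1(O)CC[C@H]2C(C)(C)[C@@H](O[Si](CC)(CC)CC)CC[C@]2(C)[C@H]1CCC(=O)[C@@]1(C)CCC2(OCCO2)C(C)(C)[C@@H]1CC1(CC)OCCO1
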